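## Retrosynthetic overview

1. The target is reached by Z-selective 1,4-hydrogenation of a conjugated triene, itself made by Horner–Wadsworth–Emmons (HWE) union of a dioxane aldehyde (13) with a bicyclic phosphonate (19).
2. The 1,2-dioxane (the only ring built in the main fragment) is closed by C3–O bond formation: a tertiary hydroperoxide opens a cis-β-lactone by SN2, with inversion, and releases the acid.
3. The tertiary C6–O bond comes from invertive perhydrolysis of a 2,2-disubstituted oxetane made from (S)-linalool; the β-lactone comes from a catalytic asymmetric ketene–aldehyde cyclocondensation.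
4. Both carbocycles are bought as 6-methoxy-1-tetralone (gem-dimethylation, Birch reduction). Ring order: oxetane, then β-lactone, then 1,2-dioxane.

Assumptions: the SMILES is read as the (2S,3S,6S)-acid with a Z exocyclic olefin (side chain cis to the ring CH2 that is bonded to the ring-fusion carbon without the gem-dimethyl neighbour). O-TMS-quinidine is taken to give the (3S,4R)-lactone in step 4; if the sense is the opposite, O-TMS-quinine is used instead.

Locants: dioxane O1, O2, C3, C6; side chain C1′–C3′ counted from C6; bicycle numbered as a naphthalene with the exocyclic olefin on C2, C1 between C2 and C8a, gem-dimethyl on C5.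

## Route

Step 1
Reactants: 1 (S)-linalool
Product: 3 (3S)-3,7-dimethyloct-6-ene-1,3-diol, via alkylborane 2 (not isolated)
Conditions: 9-BBN, THF, 0 °C → rt; then NaOH, H2O2, 0 °C
Reagents that add atoms: 9-borabicyclo[3.3.1]nonane, B1C2CCCC1CCC2 (in 2 only); hydrogen peroxide, OO
Why: Anti-Markovnikov hydroboration–oxidation in which the bulky borane takes the monosubstituted vinyl group and leaves the trisubstituted olefin, while the tertiary carbinol stereocentre (the future C6) is untouched.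

Step 2
Reactants: 3 (3S)-3,7-dimethyloct-6-ene-1,3-diol
Product: 5 (2S)-2-methyl-2-(4-methylpent-3-en-1-yl)oxetane, via monotosylate 4 (not isolated)
Conditions: n-BuLi (1.0 equiv), THF, −78 → 0 °C; TsCl (1.0 equiv), 0 °C; then KOtBu (1.1 equiv), 0 → 45 °C
Reagents that add atoms: 4-methylbenzenesulfonyl chloride, Cc1ccc(cc1)S(Cl)(=O)=O (in 4 only)
Why: Selective sulfonylation of the primary alkoxide followed by Williamson 4-exo-tet closure by the tertiary alkoxide gives the oxetane with the C–O bond of the stereocentre intact (retention).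

Step 3
Reactants: 5 (2S)-2-methyl-2-(4-methylpent-3-en-1-yl)oxetane
Product: 7 3-[(2S)-2-methyloxetan-2-yl]propanal, via ozonide 6 (not isolated)
Conditions: O3, CH2Cl2, −78 °C; then Me2S, −78 °C → rt
Reagents that add atoms: ozone, [O-][O+]=O
Why: Ozonolysis with reductive work-up cleaves the only olefin and the oxetane is inert to ozone.

Step 4
Reactants: 7 3-[(2S)-2-methyloxetan-2-yl]propanal; 8 propanoyl chloride
Product: 10 (3S,4R)-3-methyl-4-{2-[(2S)-2-methyloxetan-2-yl]ethyl}oxetan-2-one, via methylketene 9 (not isolated)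
Conditions: O-trimethylsilylquinidine (10 mol%), LiClO4, iPr2NEt, CH2Cl2/Et2O, −78 °C
Reagents that add atoms: none
Why: Cinchona alkaloid/LiClO4-catalysed acyl halide–aldehyde cyclocondensation (formal [2+2] of the ammonium enolate of methylketene) gives the cis-β-lactone, the catalyst setting lactone C3 (the final C2) and lactone C4 (the final C3 after the later inversion).

Step 5
Reactants: 10 (3S,4R)-3-methyl-4-{2-[(2S)-2-methyloxetan-2-yl]ethyl}oxetan-2-one
Product: 11 (3S,4R)-4-[(3R)-3-hydroperoxy-5-hydroxy-3-methylpentyl]-3-methyloxetan-2-one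
Conditions: H2O2 (anhydrous, in Et2O, 10 equiv), TMSOTf (0.3 equiv), Et2O, −78 → −40 °C
Reagents that add atoms: hydrogen peroxide, OO
Why: Lewis acid-promoted perhydrolysis of a 2,2-disubstituted oxetane, in which H2O2 attacks the activated tertiary C–O bond from the back (inversion) and so sets the C6 configuration, while the secondary lactone C–O bond does not ionise at this temperature.

Step 6
Reactants: 11 (3S,4R)-4-[(3R)-3-hydroperoxy-5-hydroxy-3-methylpentyl]-3-methyloxetan-2-one
Product: 12 (2S)-2-[(3S,6R)-6-(2-hydroxyethyl)-6-methyl-1,2-dioxan-3-yl]propanoic acid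
Conditions: KN(SiMe3)2 (1.05 equiv), 18-crown-6, THF, −78 → 0 °C; then cold 1 M HCl
Reagents that add atoms: none
Why: Proposed new method: intramolecular 6-exo-tet SN2 opening of a β-lactone at its β-carbon (alkyl–oxygen cleavage) by a tertiary peroxide anion; the hydroperoxide (pKa about 13) is deprotonated selectively over the alcohol and the lactone α-CH, and the soft α-effect peroxy anion is held five atoms from the strained secondary C–O bond, so backside attack closes the 1,2-dioxane with inversion at C3 and releases the carboxylate (acyl attack would need an eight-membered perester), which sets 3S and the anti C2/C3 relationship; the closest known reactions are the alkyl–oxygen opening of β-lactones by soft nucleophiles and by pendant ether oxygens (inversion) and the base-mediated cyclisation of hydroperoxides onto sulfonates or halides to give 1,2-dioxanes.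

Step 7
Reactants: 12 (2S)-2-[(3S,6R)-6-(2-hydroxyethyl)-6-methyl-1,2-dioxan-3-yl]propanoic acid
Product: 13 (2S)-2-[(3S,6R)-6-methyl-6-(2-oxoethyl)-1,2-dioxan-3-yl]propanoic acid
Conditions: Dess–Martin periodinane, CH2Cl2, 0 °C → rt
Reagents that add atoms: none
Why: Dess–Martin oxidation of the primary alcohol stops at the aldehyde, tolerates dialkyl peroxides and a free carboxylic acid, and touches no stereocentre.

Step 8
Reactants: 14 6-methoxy-3,4-dihydronaphthalen-1(2H)-one
Product: 15 6-methoxy-1,1-dimethyl-1,2,3,4-tetrahydronaphthalene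
Conditions: ZnMe2, TiCl4 (gives Me2TiCl2), CH2Cl2, −30 °C → rt
Reagents that add atoms: dimethylzinc, C[Zn]C
Why: Reetz geminal dimethylation, in which methyl addition, ionisation of the p-methoxybenzylic titanium alkoxide and a second methyl transfer replace C=O by CMe2.

Step 9
Reactants: 15 6-methoxy-1,1-dimethyl-1,2,3,4-tetrahydronaphthalene
Product: 17 5,5-dimethyl-3,4,5,6,7,8-hexahydronaphthalen-2(1H)-one, via enol ether 16 (not isolated)
Conditions: Li, NH3(l), t-BuOH, THF, −78 → −33 °C; NH4Cl; then (CO2H)2, MeOH/H2O, rt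
Reagents that add atoms: water, O
Why: Birch reduction of the anisole ring gives the 2,5-dihydroanisole with the tetrasubstituted olefin at the ring fusion, and mild oxalic acid hydrolysis of the enol ether gives the β,γ-unsaturated ketone without conjugation.

Step 10
Reactants: 17 5,5-dimethyl-3,4,5,6,7,8-hexahydronaphthalen-2(1H)-one; 18 tetraethyl methylenebis(phosphonate)
Product: 19 diethyl [(5,5-dimethyl-3,4,5,6,7,8-hexahydronaphthalen-2(1H)-ylidene)methyl]phosphonate
Conditions: NaH, THF, 0 → 40 °C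
Reagents that add atoms: none
Why: HWE olefination of the ketone with the bisphosphonate anion gives the vinylphosphonate, whose olefin geometry and any double-bond positional isomer are irrelevant because all give the same delocalised anion in step 11.

Step 11
Reactants: 13 (2S)-2-[(3S,6R)-6-methyl-6-(2-oxoethyl)-1,2-dioxan-3-yl]propanoic acid; 19 diethyl [(5,5-dimethyl-3,4,5,6,7,8-hexahydronaphthalen-2(1H)-ylidene)methyl]phosphonate
Product: 20 (2S)-2-[(3S,6R)-6-[(2E)-3-(5,5-dimethyl-3,4,5,6,7,8-hexahydronaphthalen-2-yl)prop-2-en-1-yl]-6-methyl-1,2-dioxan-3-yl]propanoic acid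
Conditions: 19 (2.3 equiv), LiN(iPr)2 (2.2 equiv), THF, −78 °C; then 13, −78 → 0 °C; cold 1 M HCl
Reagents that add atoms: none
Why: γ-Deprotonation of 19 at the doubly allylic C1 gives the extended allylic phosphonate anion, which adds through its α-carbon to the aldehyde and eliminates phosphate (HWE) to give the (E)-olefin of a conjugated triene, one equivalent of anion being spent on the carboxylic acid.

Step 12
Reactants: 20 (2S)-2-[(3S,6R)-6-[(2E)-3-(5,5-dimethyl-3,4,5,6,7,8-hexahydronaphthalen-2-yl)prop-2-en-1-yl]-6-methyl-1,2-dioxan-3-yl]propanoic acid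
Product: 21 (2S)-2-[(3S,6S)-6-[(3Z)-3-(5,5-dimethyl-3,4,5,6,7,8-hexahydronaphthalen-2(1H)-ylidene)propyl]-6-methyl-1,2-dioxan-3-yl]propanoic acid (target)
Conditions: (η6-naphthalene)Cr(CO)3 (20 mol%), H2 (4 atm), degassed acetone, 25–40 °C
Reagents that add atoms: none
Why: Arene–Cr(CO)3-catalysed 1,4-hydrogenation adds H2 to the two ends of an s-cis η4-bound diene; only the C2′=C3′–C2=C1 diene has accessible CH termini (the homoannular diene ends in two fully substituted carbons), so hydrogen goes to C2′ and C1 and the new C3′=C2 olefin has the chain cis to C1 (Z), while isolated olefins and, it is expected, the dialkyl peroxide are left alone.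

## Compound list

1 | (S)-linalool, (3S)-3,7-dimethylocta-1,6-dien-3-ol | C=C[C@@](C)(O)CCC=C(C)C | starting material
2 | 9-[(3R)-3-hydroxy-3,7-dimethyloct-6-en-1-yl]-9-borabicyclo[3.3.1]nonane | CC(C)=CCC[C@](C)(O)CCB1C2CCCC1CCC2 | intermediate
3 | (3S)-3,7-dimethyloct-6-ene-1,3-diol | OCC[C@@](C)(O)CCC=C(C)C | intermediate
4 | (3S)-3-hydroxy-3,7-dimethyloct-6-en-1-yl 4-methylbenzenesulfonate | Cc1ccc(cc1)S(=O)(=O)OCC[C@@](C)(O)CCC=C(C)C | intermediate
5 | (2S)-2-methyl-2-(4-methylpent-3-en-1-yl)oxetane | C1C[C@@](C)(O1)CCC=C(C)C | intermediate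
6 | 3,3-dimethyl-5-{2-[(2S)-2-methyloxetan-2-yl]ethyl}-1,2,4-trioxolane (epimers at C5) | C1C[C@@](C)(O1)CCC2OOC(C)(C)O2 | intermediate
7 | 3-[(2S)-2-methyloxetan-2-yl]propanal | C1C[C@@](C)(O1)CCC=O | intermediate
8 | propanoyl chloride | CCC(Cl)=O | starting material
9 | methylketene | CC=C=O | intermediate
10 | (3S,4R)-3-methyl-4-{2-[(2S)-2-methyloxetan-2-yl]ethyl}oxetan-2-one | C[C@H]1[C@@H](CC[C@@]2(C)CCO2)OC1=O | intermediate
11 | (3S,4R)-4-[(3R)-3-hydroperoxy-5-hydroxy-3-methylpentyl]-3-methyloxetan-2-one | C[C@H]1[C@@H](CC[C@](C)(CCO)OO)OC1=O | intermediate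
12 | (2S)-2-[(3S,6R)-6-(2-hydroxyethyl)-6-methyl-1,2-dioxan-3-yl]propanoic acid | C[C@H](C(=O)O)[C@@H]1CC[C@](C)(CCO)OO1 | intermediate
13 | (2S)-2-[(3S,6R)-6-methyl-6-(2-oxoethyl)-1,2-dioxan-3-yl]propanoic acid | C[C@H](C(=O)O)[C@@H]1CC[C@](C)(CC=O)OO1 | intermediate
14 | 6-methoxy-3,4-dihydronaphthalen-1(2H)-one | COc1ccc2c(c1)CCCC2=O | starting material
15 | 6-methoxy-1,1-dimethyl-1,2,3,4-tetrahydronaphthalene | COc1ccc2c(c1)CCCC2(C)C | intermediate
16 | 6-methoxy-1,1-dimethyl-1,2,3,4,5,8-hexahydronaphthalene | COC1=CCC2=C(C1)CCCC2(C)C | intermediate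
17 | 5,5-dimethyl-3,4,5,6,7,8-hexahydronaphthalen-2(1H)-one | O=C1CCC2=C(C1)CCCC2(C)C | intermediate
18 | tetraethyl methylenebis(phosphonate) | CCOP(=O)(OCC)CP(=O)(OCC)OCC | starting material
19 | diethyl [(5,5-dimethyl-3,4,5,6,7,8-hexahydronaphthalen-2(1H)-ylidene)methyl]phosphonate (E/Z mixture) | CCOP(=O)(OCC)C=C1CCC2=C(C1)CCCC2(C)C | intermediate
20 | (2S)-2-[(3S,6R)-6-[(2E)-3-(5,5-dimethyl-3,4,5,6,7,8-hexahydronaphthalen-2-yl)prop-2-en-1-yl]-6-methyl-1,2-dioxan-3-yl]propanoic acid | C[C@H](C(=O)O)[C@@H]1CC[C@](C)(C/C=C/C2=CC3=C(CC2)C(C)(C)CCC3)OO1 | intermediate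
21 | (2S)-2-[(3S,6S)-6-[(3Z)-3-(5,5-dimethyl-3,4,5,6,7,8-hexahydronaphthalen-2(1H)-ylidene)propyl]-6-methyl-1,2-dioxan-3-yl]propanoic acid | C[C@H](C(=O)O)[C@@H]1CC[C@](C)(CC/C=C2/CCC3=C(CCCC3(C)C)C2)OO1 | target

## Step count and risks

Total steps: 12 (steps 1–7 for the peroxide fragment, 8–10 for the bicycle, 11–12 for union and finish). Longest linear sequence: 9 (steps 1–7, 11, 12).

The three steps most likely to fail:

**Step 6 (the proposed new step).** The peroxy anion may attack the lactone carbonyl, or the lactone may eliminate instead of being opened. The fallback uses known chemistry, sets out from 7 and comes back at 12. Aldehyde 7 is crotylated with the antipode of (Z)-crotyl-B(Ipc)2 that gives the syn alcohol (3R,4R)-4-methyl-1-[(2S)-2-methyloxetan-2-yl]hex-5-en-3-ol F1 (Brown crotylboration, NaOH/H2O2 work-up). MsCl/Et3N gives (3R,4R)-4-methyl-1-[(2S)-2-methyloxetan-2-yl]hex-5-en-3-yl methanesulfonate F2. The oxetane is perhydrolysed as in step 5 to (3R,4R,7R)-7-hydroperoxy-9-hydroxy-3,7-dimethylnon-1-en-4-yl methanesulfonate F3. KOtBu/18-crown-6 then closes the ring by the known displacement of a secondary sulfonate by a hydroperoxide (inversion at C3), giving 2-[(3R,6S)-6-[(2R)-but-3-en-2-yl]-3-methyl-1,2-dioxan-3-yl]ethan-1-ol F4. Ozonolysis (O3; Me2S) gives (2S)-2-[(3S,6R)-6-(2-hydroxyethyl)-6-methyl-1,2-dioxan-3-yl]propanal F5, and NaClO2/NaH2PO4/2-methylbut-2-ene gives 12.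

**Step 5.** The β-lactone may not survive TMSOTf/H2O2 (premature closure of 11 to 12 would be harmless). The fallback sets out from 5 and comes back at 11. Oxetane 5 is perhydrolysed before any lactone is present, giving (3R)-3-hydroperoxy-3,7-dimethyloct-6-en-1-ol F6. 2-Methoxypropene/PPTS masks both OH and OOH, giving (6R)-6-[(2-methoxypropan-2-yl)peroxy]-8-[(2-methoxypropan-2-yl)oxy]-2,6-dimethyloct-2-ene F7. Ozonolysis (O3; Me2S) gives (4R)-4-[(2-methoxypropan-2-yl)peroxy]-6-[(2-methoxypropan-2-yl)oxy]-4-methylhexanal F8. The cyclocondensation of step 4 gives (3S,4R)-4-{(3R)-3-[(2-methoxypropan-2-yl)peroxy]-5-[(2-methoxypropan-2-yl)oxy]-3-methylpentyl}-3-methyloxetan-2-one F9, and AcOH/THF/H2O removes both acetal groups to give 11.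

**Step 12.** The low-valent chromium catalyst may reduce the O–O bond; this compatibility is untested. The fallback fixes the olefin geometry on the bicycle in the absence of the peroxide and joins the fragments with palladium, which 1,2-dioxanes are known to tolerate. It sets out from 17 and 12 and comes back at 21.
- Ketone 17 with KN(SiMe3)2/PhNTf2 gives 5,5-dimethyl-3,4,5,6,7,8-hexahydronaphthalen-2-yl trifluoromethanesulfonate F10.
- Pd(PPh3)4/CO/Bu3SnH gives 5,5-dimethyl-3,4,5,6,7,8-hexahydronaphthalene-2-carbaldehyde F11.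
- RhCl(PPh3)3-catalysed 1,4-hydrosilylation with Et3SiH through the s-cis enal gives triethyl{[(Z)-(5,5-dimethyl-3,4,5,6,7,8-hexahydronaphthalen-2(1H)-ylidene)methyl]oxy}silane F12.
- MeLi then PhNTf2 gives (Z)-(5,5-dimethyl-3,4,5,6,7,8-hexahydronaphthalen-2(1H)-ylidene)methyl trifluoromethanesulfonate F13.
- Alcohol 12 with I2/PPh3/imidazole (0 °C, short contact) gives (2S)-2-[(3S,6R)-6-(2-iodoethyl)-6-methyl-1,2-dioxan-3-yl]propanoic acid F14.
- Zinc insertion gives the alkylzinc iodide {2-[(3R,6S)-6-[(1S)-1-carboxyethyl]-3-methyl-1,2-dioxan-3-yl]ethyl}(iodo)zinc F15, and Negishi coupling with F13 (Pd(PPh3)4, retention of olefin geometry) gives 21.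

## Further compounds

F1 | step 6 | (3R,4R)-4-methyl-1-[(2S)-2-methyloxetan-2-yl]hex-5-en-3-ol | C[C@H](C=C)[C@H](O)CC[C@@]1(C)CCO1
F2 | step 6 | (3R,4R)-4-methyl-1-[(2S)-2-methyloxetan-2-yl]hex-5-en-3-yl methanesulfonate | C[C@H](C=C)[C@H](OS(C)(=O)=O)CC[C@@]1(C)CCO1
F3 | step 6 | (3R,4R,7R)-7-hydroperoxy-9-hydroxy-3,7-dimethylnon-1-en-4-yl methanesulfonate | C[C@H](C=C)[C@H](OS(C)(=O)=O)CC[C@](C)(CCO)OO
F4 | step 6 | 2-[(3R,6S)-6-[(2R)-but-3-en-2-yl]-3-methyl-1,2-dioxan-3-yl]ethan-1-ol | C[C@H](C=C)[C@@H]1CC[C@](C)(CCO)OO1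
F5 | step 6 | (2S)-2-[(3S,6R)-6-(2-hydroxyethyl)-6-methyl-1,2-dioxan-3-yl]propanal | C[C@H](C=O)[C@@H]1CC[C@](C)(CCO)OO1
F6 | step 5 | (3R)-3-hydroperoxy-3,7-dimethyloct-6-en-1-ol | CC(C)=CCC[C@](C)(CCO)OO
F7 | step 5 | (6R)-6-[(2-methoxypropan-2-yl)peroxy]-8-[(2-methoxypropan-2-yl)oxy]-2,6-dimethyloct-2-ene | CC(C)=CCC[C@](C)(CCOC(C)(C)OC)OOC(C)(C)OC
F8 | step 5 | (4R)-4-[(2-methoxypropan-2-yl)peroxy]-6-[(2-methoxypropan-2-yl)oxy]-4-methylhexanal | O=CCC[C@](C)(CCOC(C)(C)OC)OOC(C)(C)OC
F9 | step 5 | (3S,4R)-4-{(3R)-3-[(2-methoxypropan-2-yl)peroxy]-5-[(2-methoxypropan-2-yl)oxy]-3-methylpentyl}-3-methyloxetan-2-one | C[C@H]1[C@@H](CC[C@](C)(CCOC(C)(C)OC)OOC(C)(C)OC)OC1=O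
F10 | step 12 | 5,5-dimethyl-3,4,5,6,7,8-hexahydronaphthalen-2-yl trifluoromethanesulfonate | O=S(=O)(OC1=CC2=C(CC1)C(C)(C)CCC2)C(F)(F)F
F11 | step 12 | 5,5-dimethyl-3,4,5,6,7,8-hexahydronaphthalene-2-carbaldehyde | O=CC1=CC2=C(CC1)C(C)(C)CCC2
F12 | step 12 | triethyl{[(Z)-(5,5-dimethyl-3,4,5,6,7,8-hexahydronaphthalen-2(1H)-ylidene)methyl]oxy}silane | CC[Si](CC)(CC)O/C=C1/CCC2=C(CCCC2(C)C)C1
F13 | step 12 | (Z)-(5,5-dimethyl-3,4,5,6,7,8-hexahydronaphthalen-2(1H)-ylidene)methyl trifluoromethanesulfonate | O=S(=O)(O/C=C1/CCC2=C(CCCC2(C)C)C1)C(F)(F)F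
F14 | step 12 | (2S)-2-[(3S,6R)-6-(2-iodoethyl)-6-methyl-1,2-dioxan-3-yl]propanoic acid | C[C@H](C(=O)O)[C@@H]1CC[C@](C)(CCI)OO1
F15 | step 12 | {2-[(3R,6S)-6-[(1S)-1-carboxyethyl]-3-methyl-1,2-dioxan-3-yl]ethyl}(iodo)zinc | C[C@H](C(=O)O)[C@@H]1CC[C@](C)(CC[Zn]I)OO1
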